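**Strategy**

Everything rests on disconnecting the benzene ring's ortho-hydroxyaryl ketone pair: the C1–carbonyl bond to the (R)-2-methylbutanoyl group and the neighbouring C6–O bond are made together from an aryne spanning C1/C6 and the intact chiral acid. Fluoride-triggered insertion of this aryne into the acid C–O bond delivers ketone and phenol in one operation, the C2 oxygen beside the triple bond dictating the orientation, so the epimerisable acyl group arrives without Lewis acid. The precursor is a 2-(trimethylsilyl)aryl triflate bearing two MOM ethers and the ring methyl, built from 2-methylresorcinol. Later, iodine at C5 is exchanged for a masked acetyl before O4 is geranylated, so palladium never meets the allylic ether.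

Key step: step 5

Assumption: ring positions are numbered as in the target (C1 2-methylbutanoyl, C2 OH, C3 CH3, C4 O-geranyl, C5 acetyl, C6 OH); the single stereocentre is R, is bought with (R)-2-methylbutanoic acid and never becomes a reacting centre.

**Route**

Step 1
Reactants: 1 2-methylresorcinol
Product: 2 1,3-bis(methoxymethoxy)-2-methylbenzene
Conditions: NaH, MOMCl, DMF, 0 °C → rt
Reagents that add atoms: chloromethyl methyl ether, COCCl
Why: Double Williamson O-alkylation of the two phenoxides with the reactive α-chloro ether, the symmetrical diol offering no other nucleophilic site.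

Step 2
Reactants: 2 1,3-bis(methoxymethoxy)-2-methylbenzene
Product: 4 3,5-bis(methoxymethoxy)-4-methylphenol, via aryl pinacol boronate 3 (not isolated)
Conditions: [Ir(OMe)(cod)]2 (1.5 mol %), 4,4'-di-tert-butyl-2,2'-bipyridine (3 mol %), B2pin2 (1 equiv), THF, 80 °C; then aq. H2O2, NaOH, 0 °C → rt; NH4Cl work-up
Reagents that add atoms: bis(pinacolato)diboron, CC1(C)OB(OC1(C)C)B1OC(C)(C)C(C)(C)O1 (boron of 3 only); hydrogen peroxide, OO (phenol oxygen of 4)
Why: Iridium-catalysed aromatic C–H borylation is sterically controlled and so takes the one ring C–H without an ortho substituent (meta to both MOM ethers), and basic peroxide oxidation of the C–B bond (aryl 1,2-shift from boron to oxygen) gives the phenol under conditions to which MOM acetals are inert.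

Step 3
Reactants: 4 3,5-bis(methoxymethoxy)-4-methylphenol
Product: 5 2-bromo-3,5-bis(methoxymethoxy)-4-methylphenol
Conditions: NBS (1.0 equiv), CH2Cl2, −78 → 0 °C, dark
Reagents that add atoms: N-bromosuccinimide, O=C1CCC(=O)N1Br
Why: Electrophilic aromatic bromination goes ortho to the free hydroxyl (the para position holds the methyl), and because the two ortho sites are equivalent by symmetry one equivalent at low temperature should give a single monobromide.

Step 4
Reactants: 5 2-bromo-3,5-bis(methoxymethoxy)-4-methylphenol
Product: 8 3,5-bis(methoxymethoxy)-4-methyl-2-(trimethylsilyl)phenyl trifluoromethanesulfonate, via aryl trimethylsilyl ether 6 (not isolated), via lithium 2-silylphenoxide 7 (not isolated)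
Conditions: HMDS, THF, 65 °C, then evaporate; n-BuLi, THF, −78 °C; Tf2O, −78 → 0 °C
Reagents that add atoms: hexamethyldisilazane, C[Si](C)(C)N[Si](C)(C)C; n-butyllithium, [Li]CCCC (lithium of 7 only); trifluoromethanesulfonic anhydride, O=S(=O)(OS(=O)(=O)C(F)(F)F)C(F)(F)F
Why: The standard entry to ortho-silylaryl triflates: O-silylation, bromine–lithium exchange and 1,3-retro-Brook O→C silyl migration put the trimethylsilyl group on the carbon that carried bromine, and the lithium phenoxide so released is triflated at low temperature, where the MOM acetals are not attacked.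

Step 5
Reactants: 8 3,5-bis(methoxymethoxy)-4-methyl-2-(trimethylsilyl)phenyl trifluoromethanesulfonate; 9 (R)-2-methylbutanoic acid
Product: 12 (2R)-1-[6-hydroxy-2,4-bis(methoxymethoxy)-3-methylphenyl]-2-methylbutan-1-one, via aryne 10 (not isolated), via C1 aryl anion 11 (not isolated)
Conditions: CsF (4 equiv), THF, 125 °C, sealed tube (8 in slight excess over 9); aq. NH4Cl work-up
Reagents that add atoms: cesium fluoride, [Cs+].[F-] (cesium counter-ion of 11 only)
Why: CsF attacks silicon of 8 and triflate leaves, unveiling aryne 10 whose strained triple bond joins the future C1 and C6; the cesium salt of 9, formed in the same medium, then bonds through oxygen to C6, the terminus that is distal to the C2 OMOM group and sterically open, so that the negative charge arrives at C1 next to the electron-withdrawing C2–O bond (aryl anion 11). That carbanion closes onto its own ester carbonyl to a transient four-membered alkoxide, whose ring C–O bond breaks to release the C6 phenoxide and leave the acyl group on C1, so the net result is insertion of the aryne into the acyl C–O bond of the acid. The closest known reaction is exactly this fluoride-induced aryne insertion of carboxylic acids to ortho-hydroxyaryl ketones, mechanistically an aryne-triggered relative of the anionic Fries shift. No ring of the product is closed and no stereocentre is made; the R centre of 9 is only carried along, sitting in a non-enolisable carboxylate before the transfer and in a ketone conjugated to an ortho-phenoxide afterwards, whose α-deprotonation would require a dianion. The step needs regioselectivity (oxygen at C6, acyl at C1), which the 3-alkoxyaryne polarisation by the C2 OMOM group secures while C5 beside C6 bears only hydrogen, and it needs acyl transfer to outrun protonation of 11, which the hot aprotic THF medium and the proximity of the ester carbonyl favour.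

Step 6
Reactants: 12 (2R)-1-[6-hydroxy-2,4-bis(methoxymethoxy)-3-methylphenyl]-2-methylbutan-1-one
Product: 13 (2R)-2-methyl-1-(2,4,6-trihydroxy-3-methylphenyl)butan-1-one
Conditions: HCl (cat.), MeOH, rt → 40 °C
Reagents that add atoms: none
Why: Acid-catalysed acetal exchange with methanol removes both MOM groups as dimethoxymethane, and the hindered, doubly ortho-substituted aryl ketone should not enolise under such mild acid, so the R centre is kept.

Step 7
Reactants: 13 (2R)-2-methyl-1-(2,4,6-trihydroxy-3-methylphenyl)butan-1-one
Product: 14 (2R)-1-(2,4,6-trihydroxy-3-iodo-5-methylphenyl)-2-methylbutan-1-one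
Conditions: NIS (1.0 equiv), MeCN, 0 °C, dark
Reagents that add atoms: N-iodosuccinimide, O=C1CCC(=O)N1I
Why: Electrophilic aromatic iodination can only occur at C5, the single unsubstituted ring carbon, which is activated by all three hydroxyls, and it is done while no alkene is present.

Step 8
Reactants: 14 (2R)-1-(2,4,6-trihydroxy-3-iodo-5-methylphenyl)-2-methylbutan-1-one
Product: 15 (2R)-1-[3-(1-ethoxyethenyl)-2,4,6-trihydroxy-5-methylphenyl]-2-methylbutan-1-one
Conditions: tributyl(1-ethoxyvinyl)stannane (1.5 equiv), PdCl2(PPh3)2 (5 mol %), Et3N (3 equiv), 1,4-dioxane, 90 °C; aq. KF/NaHCO3 work-up, Et3N-deactivated silica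
Reagents that add atoms: tributyl(1-ethoxyvinyl)stannane, CCCC[Sn](CCCC)(CCCC)C(=C)OCC
Why: Stille cross-coupling at the C5–I bond (oxidative addition to zerovalent palladium formed in situ, tin-to-palladium transfer of the 1-ethoxyvinyl group, reductive elimination) is run before any allylic ether exists, so neither π-allyl ionisation nor intramolecular Heck cyclisation can intervene, and it leaves C5 with a masked acetyl that does not chelate O4.

Step 9
Reactants: 15 (2R)-1-[3-(1-ethoxyethenyl)-2,4,6-trihydroxy-5-methylphenyl]-2-methylbutan-1-one; 16 geranyl bromide ((2E)-1-bromo-3,7-dimethylocta-2,6-diene)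
Product: 18 (2R)-1-[3-acetyl-4-{[(2E)-3,7-dimethylocta-2,6-dien-1-yl]oxy}-2,6-dihydroxy-5-methylphenyl]-2-methylbutan-1-one, via geranylated enol ether 17 (not isolated)
Conditions: K2CO3 (1.1 equiv), 16 (1.05 equiv), acetone, rt; then 0.5 M HCl, THF, 0 °C, short contact
Reagents that add atoms: water, O
Why: Williamson etherification (SN2 at the primary allylic bromide, E geometry untouched) takes place at O4 because one equivalent of weak base ionises only this most acidic hydroxyl, para to the C1 ketone and not chelated, whereas O2 and O6 flank the carbonyl; brief dilute acid then hydrolyses the enol ether to the C5 acetyl much faster than it can affect the geranyl ether or the α-stereocentre.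

**Compound list**

1 | 2-methylresorcinol (2-methylbenzene-1,3-diol) | Cc1c(O)cccc1O | starting material
2 | 1,3-bis(methoxymethoxy)-2-methylbenzene | COCOc1cccc(OCOC)c1C | intermediate
3 | 2-[3,5-bis(methoxymethoxy)-4-methylphenyl]-4,4,5,5-tetramethyl-1,3,2-dioxaborolane | COCOc1cc(cc(OCOC)c1C)B1OC(C)(C)C(C)(C)O1 | intermediate (not isolated)
4 | 3,5-bis(methoxymethoxy)-4-methylphenol | COCOc1cc(O)cc(OCOC)c1C | intermediate
5 | 2-bromo-3,5-bis(methoxymethoxy)-4-methylphenol | COCOc1cc(O)c(Br)c(OCOC)c1C | intermediate
6 | [2-bromo-3,5-bis(methoxymethoxy)-4-methylphenoxy]trimethylsilane | COCOc1cc(O[Si](C)(C)C)c(Br)c(OCOC)c1C | intermediate (not isolated)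
7 | lithium 3,5-bis(methoxymethoxy)-4-methyl-2-(trimethylsilyl)phenoxide | [Li+].[O-]c1cc(OCOC)c(C)c(OCOC)c1[Si](C)(C)C | intermediate (not isolated)
8 | 3,5-bis(methoxymethoxy)-4-methyl-2-(trimethylsilyl)phenyl trifluoromethanesulfonate | C[Si](C)(C)c1c(OCOC)c(C)c(OCOC)cc1OS(=O)(=O)C(F)(F)F | intermediate
9 | (R)-2-methylbutanoic acid | CC[C@@H](C)C(=O)O | starting material
10 | 3,5-bis(methoxymethoxy)-4-methylbenzyne (1,2-didehydro arene) | COCOC1=C(C)C(OCOC)=CC#C1 | intermediate (not isolated)
11 | cesium 2,4-bis(methoxymethoxy)-3-methyl-6-{[(2R)-2-methylbutanoyl]oxy}benzen-1-ide | CC[C@@H](C)C(=O)Oc1cc(OCOC)c(C)c(OCOC)[c-]1.[Cs+] | intermediate (not isolated)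
12 | (2R)-1-[6-hydroxy-2,4-bis(methoxymethoxy)-3-methylphenyl]-2-methylbutan-1-one | CC[C@@H](C)C(=O)c1c(OCOC)c(C)c(OCOC)cc1O | intermediate
13 | (2R)-2-methyl-1-(2,4,6-trihydroxy-3-methylphenyl)butan-1-one | CC[C@@H](C)C(=O)c1c(O)c(C)c(O)cc1O | intermediate
14 | (2R)-1-(2,4,6-trihydroxy-3-iodo-5-methylphenyl)-2-methylbutan-1-one | CC[C@@H](C)C(=O)c1c(O)c(C)c(O)c(I)c1O | intermediate
15 | (2R)-1-[3-(1-ethoxyethenyl)-2,4,6-trihydroxy-5-methylphenyl]-2-methylbutan-1-one | CC[C@@H](C)C(=O)c1c(O)c(C)c(O)c(C(=C)OCC)c1O | intermediate
16 | geranyl bromide ((2E)-1-bromo-3,7-dimethylocta-2,6-diene) | CC(C)=CCC/C(C)=C/CBr | starting material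
17 | (2R)-1-[4-{[(2E)-3,7-dimethylocta-2,6-dien-1-yl]oxy}-3-(1-ethoxyethenyl)-2,6-dihydroxy-5-methylphenyl]-2-methylbutan-1-one | CC[C@@H](C)C(=O)c1c(O)c(C)c(OC/C=C(\C)CCC=C(C)C)c(C(=C)OCC)c1O | intermediate (not isolated)
18 | (2R)-1-[3-acetyl-4-{[(2E)-3,7-dimethylocta-2,6-dien-1-yl]oxy}-2,6-dihydroxy-5-methylphenyl]-2-methylbutan-1-one | CC[C@@H](C)C(=O)c1c(O)c(C)c(OC/C=C(\C)CCC=C(C)C)c(C(C)=O)c1O | target

**Totals**

Total step count: 9. Longest linear sequence: 9 steps (1 → 18).

**Steps most likely to fail**

Step 5. The aryl anion may be protonated before it reaches the ester carbonyl, which would give plain O-arylation and no C1–carbonyl bond. Slow enolisation during the long heating with fluoride could also erode the R centre; the enantiomeric purity of 12 should be checked by chiral HPLC. Fallback: from 5, esterification with 9 (EDC·HCl, cat. DMAP, CH2Cl2, 0 °C) should give 2-bromo-3,5-bis(methoxymethoxy)-4-methylphenyl (2R)-2-methylbutanoate F1. Bromine–lithium exchange (t-BuLi, 2 equiv, THF, −100 °C) then triggers a 1,3 O→C acyl shift, an anionic Fries rearrangement started by halogen–metal exchange. After aqueous NH4Cl this comes back to the route at 12, with the acyl group on the same carbon and without heating.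

Step 8. The acidic free phenols may protonate the stannane or the new enol ether, phenoxide binding may slow the catalyst, or the electron-rich C5–I bond may be reduced instead of coupled. Fallback: from 14, peracetylation (Ac2O, pyridine, cat. DMAP, CH2Cl2) should give 2-iodo-4-methyl-6-[(2R)-2-methylbutanoyl]benzene-1,3,5-triyl triacetate F2. Stille coupling with the same stannane (PdCl2(PPh3)2, dioxane, 90 °C, no amine) gives 2-(1-ethoxyethenyl)-4-methyl-6-[(2R)-2-methylbutanoyl]benzene-1,3,5-triyl triacetate F3. Methanolysis of the three aryl acetates (K2CO3, MeOH, 0 °C) leaves the enol ether alone and comes back to the route at 15.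

Step 9. Alkylation may spread to O2 or O6 (over-alkylation). The enol ether may also be lost before the ether is formed, which would erase the difference between O2 and O4, and too long an acid contact could ionise the geranyl ether. Fallback: from 15, Mitsunobu etherification with geraniol (PPh3, DIAD, THF, 0 °C, betaine preformed) replaces base-and-halide alkylation by a redox condensation. The betaine deprotonates only the most acidic hydroxyl and no phenoxide is ever present in excess. It leads to the same intermediate 17, which is hydrolysed with oxalic acid in wet THF, coming back to the route at 18; no new compound is made (F0).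

**Further compounds**

F1 | step 5 | 2-bromo-3,5-bis(methoxymethoxy)-4-methylphenyl (2R)-2-methylbutanoate | CC[C@@H](C)C(=O)Oc1cc(OCOC)c(C)c(OCOC)c1Br
F2 | step 8 | 2-iodo-4-methyl-6-[(2R)-2-methylbutanoyl]benzene-1,3,5-triyl triacetate | CC[C@@H](C)C(=O)c1c(OC(C)=O)c(C)c(OC(C)=O)c(I)c1OC(C)=O
F3 | step 8 | 2-(1-ethoxyethenyl)-4-methyl-6-[(2R)-2-methylbutanoyl]benzene-1,3,5-triyl triacetate | CC[C@@H](C)C(=O)c1c(OC(C)=O)c(C)c(OC(C)=O)c(C(=C)OCC)c1OC(C)=O
F0 | step 9 | none | none
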